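# Proposed synthesis of CNP0400980.1 (31) by oxidative quinone methide cyclisation

## The problem

Target 31 is a trans-2-aryl-3-(acyloxymethyl)-2,3-dihydro-1-benzofuran. Ring A (the benzo ring, with OMe at C7 and a (Z)-3-oxoprop-1-enyl chain at C5) is fused through O1 and C3a/C7a to a dihydrofuran. C2 of that ring carries ring B (4-hydroxy-3-methoxyphenyl), and C3 carries a CH2O arm esterified with 4-hydroxybenzoic acid.

There are two adjacent stereocentres, C2 (S) and C3 (R), trans to each other. C2 is an aryl ether carbon and para-hydroxybenzylic, so it can open to a quinone methide and close again; it can therefore be left to relay and thermodynamic control. C3 is a plain benzylic CH with no acidifying neighbour, so it must be set absolutely and can then steer C2.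

Three groups will not survive rough treatment. The Z-enal drifts to E under acid, base, nucleophiles or light. The aryl ester is lost to hydride and hydroxide. The two phenols are oxidisable and, as phenoxides, can trigger ring opening at C2. The ester therefore has to be introduced after the side chain has been reduced, and the enal has to appear late.

The feature that carries the plan is that C2 is para to the hydroxyl of ring B. The O1–C2 bond can therefore be made from a CH2 group by oxidation to a para-quinone methide and capture by the ring A phenol. The ring A phenol itself sits para to a formyl group and has no para benzylic hydrogen, so it should stay out of the oxidation. Ring A carries the substitution pattern of vanillin, and ring B is bought with that pattern already in place.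

## Retrosynthesis

**Ester and phenol protection (31 ⇐ 30 ⇐ 25 + 28).** The last bond cut is the ester C–O bond between the C3 CH2O arm and the 4-hydroxybenzoyl unit. It must come after all hydride chemistry. Both phenols of the penultimate compound 30 are silyl ethers, so one buffered fluoride treatment gives 31. The acid partner 28 comes from 4-hydroxybenzoic acid 26. The acylation of 25 must not isomerise the Z-enal, so it is run without a nucleophilic catalyst.

**Z-enal (25 ⇐ 24 ⇐ 23 ⇐ 22).** The Cα=Cβ bond of the side chain is cut back to aryl aldehyde 22.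
- A Still–Gennari olefination is preferred to a stabilised Wittig reagent, which would give the E isomer.
- It is preferred to an alkyne semireduction, which would need an aryl halide where vanillin already supplies the aldehyde.
- Ester 23 is reduced to diol 24, and the allylic alcohol alone is oxidised to enal 25.
- The spectator group on the CH2O arm is a pivalate rather than a silyl ether. The hydride that reduces the acrylate removes it in the same step, so no deprotection has to be run on the Z-enal.
- The forward steps need high Z selectivity and an oxidant that distinguishes an allylic from a saturated primary alcohol.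

**Phenol silylation (22 ⇐ 21).** The free ring B phenol of 21 is capped before the strongly basic olefination, because its phenoxide could reopen the ring at C2.

**Key disconnection (21 ⇐ 19 through 20).** The O1–C2 bond is cut. The precursor 19 is an acyclic 1,2-diarylpropane with one stereocentre and a CH2 group where C2 will be. Oxidation of its ring B phenol gives quinone methide 20, which the ring A phenol captures.
- The alternative of displacing a C2 leaving group would need a second, configurationally defined carbinol centre that is destroyed anyway.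
- Cutting C2–C3 or C3–C3a would forfeit the use of two vanillin-type rings.
- The forward step must oxidise ring B and not ring A, and must close trans to the C3 substituent.

**Unmasking (19 ⇐ 17 ⇐ 16).** The two phenols of 19 are carried as benzyl ethers and the formyl group as a 5,5-dimethyl-1,3-dioxane. Both come off in one telescoped operation from 17. The pivalate of 17 is put on alcohol 16.

**Stereocentre (16 ⇐ 15 ⇐ 11 + 13).** The C3–CH2(ring B) bond is cut. The forward reaction is the alkylation of the sodium enolate of arylacetyl imide 11 with benzylic bromide 13, followed by reductive removal of the auxiliary.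
- This is preferred to an aldol construction, which would add an oxygen that has to be removed.
- It is preferred to an asymmetric hydrogenation, whose sense on this substrate would have to be found.
- The (R)-4-benzyl auxiliary 9 is required for the (R) centre.
- Both fragments are achiral and simple.

**Arylacetic acid (11 ⇐ 8 + 9; 8 ⇐ 7 ⇐ 6 ⇐ 5 ⇐ 4 ⇐ 3 ⇐ 1 + 2; 13 ⇐ 12).** The CH2CO2H group ortho to the ring A oxygen is traced to an allyl group. The allyl group is put on the free ortho position of vanillin 1 by O-allylation with allyl bromide 2 and Claisen rearrangement (3 to 4). Phenol and aldehyde are then protected (5, 6), and the alkene is cut down by one carbon to aldehyde 7 and acid 8. Bromide 13 is made from the purchased alcohol 12.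

## Roads not taken

**Alternative 1:** Ring A would be built last.
- **Cut:** C3a–C4 and C7–C7a.
- **Key step:** the silyl ketene acetal A3 of the trans-disubstituted lactone A2 would add to methyl 3-bromocoumalate A4. The bicyclic adduct would aromatise by decarboxylation and loss of the silyloxy group to give bromo ester A1.
- **Merits:** both stereocentres are fixed in a saturated lactone before any arene is present. No two phenols have to be told apart, and no benzylic oxidation has to be selective.
- **Weak points:**
  - C7 arrives as bromide and C5 as an ester. A hindered aryl C–O coupling and a two-step redox adjustment are needed to reach what vanillin supplies for nothing.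
  - A2 needs its own asymmetric synthesis of two contiguous centres, about as long as the auxiliary sequence here.
  - The thermal cycloaddition relies on the polarisation of the pyranone for its regiochemistry.
- **Comparison:** this route is better at keeping the stereocentres away from an oxidant. It is longer and less atom-economical. The chosen plan has to set against it a chemoselective oxidation that the substrate is designed to favour.

**Alternative 2:** The dihydrofuran would come from ring contraction of a flavanone.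
- **Cut:** C3–C3a, made by a 1,2-shift of ring A.
- **Key step:** a hypervalent iodine oxidant in an acidic orthoester medium would attack the enol ether of flavanone A6 at its CH2 carbon. Ring A would migrate to that carbon and the old carbonyl carbon would become the ester of A5.
- **Merits:** A6 is reachable in very few steps from simple aromatic carbonyl building blocks. The contraction is a known reaction type, is trans-selective, and places a carboxyl carbon where the CH2O arm is needed.
- **Weak points:**
  - The only stereocontrol is the C2 centre of A6. It opens by retro-oxa-Michael reaction under acid or base and would face a strongly acidic oxidation.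
  - The migration of ring A competes with migration of the electron-rich ring B; the acetate on ring B only moderates this.
  - The migrating ring must be electron-rich, so C5 has to be a bromide that is turned into the formyl group later.
- **Comparison:** if A6 were available and stable in high enantiomeric purity, this road would reach the core in roughly half the steps; in step economy it is better. The chosen plan sets against it a C3 centre that is made by a dependable auxiliary alkylation and cannot epimerise, with C2 relayed from it, and the formyl group in place from the start.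

**Alternative 3:** The C3–CH2OH bond and the O1–C2 bond would form in one step.
- **Cut:** C3–CH2OH and O1–C2, from stilbene A8 and formaldehyde A9.
- **Key step:** a confined chiral Brønsted acid would activate A9. The alkene carbon of A8 next to ring A would attack it, and the ortho phenol would capture the benzylic cation at C2 to give alcohol A7.
- **Merits:** this is the shortest conceivable route. It is catalytic, sets both stereocentres and the ring at once, and delivers the free CH2OH ready for esterification.
- **Weak points:**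
  - This Prins-type hydroxymethylation with phenol capture has not been shown on an electron-rich, phenol-bearing stilbene.
  - Direct protonation of A8 followed by phenol capture would give the ring without the C1 unit.
  - A9 can hydroxymethylate the activated arenes.
  - Facial control over a large diaryl alkene is uncertain.
  - The bromide still has to become the Z-enal.
- **Comparison:** in step count it would be clearly superior if it worked. The chosen plan sets against it that every step belongs to a known reaction type and that its one selectivity question lies in a step with close precedent.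

Key step: step 13

Remark on the chemistry: (4-benzyloxy-3-methoxyphenyl)methanol 12 is taken as a purchased compound. Locants O1, C2, C3, C3a, C5, C7 and C7a refer to the 2,3-dihydro-1-benzofuran core of 31.

## Route

Step 1
Reactants: 1 vanillin (4-hydroxy-3-methoxybenzaldehyde); 2 allyl bromide
Product: 3 3-methoxy-4-(prop-2-enyloxy)benzaldehyde
Conditions: K2CO3, acetone, reflux
Reagents that add atoms: none
Why: Williamson ether synthesis; the phenoxide of 1 displaces bromide from the allylic halide and the aldehyde is inert to carbonate.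

Step 2
Reactants: 3 3-methoxy-4-(prop-2-enyloxy)benzaldehyde
Product: 4 4-hydroxy-3-methoxy-5-(prop-2-enyl)benzaldehyde
Conditions: neat, N2, 200 °C
Reagents that add atoms: none
Why: Aromatic Claisen rearrangement; the [3,3] shift can only end productively at the unsubstituted ortho carbon, because the other ortho position carries OMe and the para position carries the formyl group, and tautomerisation then restores the phenol.

Step 3
Reactants: 4 4-hydroxy-3-methoxy-5-(prop-2-enyl)benzaldehyde
Product: 5 4-benzyloxy-3-methoxy-5-(prop-2-enyl)benzaldehyde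
Conditions: BnBr, K2CO3, DMF, rt
Reagents that add atoms: benzyl bromide, BrCc1ccccc1
Why: Williamson benzylation of the phenol; the benzyl ether tolerates the oxidants, the amide base and the hydride used later and leaves by hydrogenolysis.

Step 4
Reactants: 5 4-benzyloxy-3-methoxy-5-(prop-2-enyl)benzaldehyde
Product: 6 2-[4-benzyloxy-3-methoxy-5-(prop-2-enyl)phenyl]-5,5-dimethyl-1,3-dioxane
Conditions: 2,2-dimethylpropane-1,3-diol, p-TsOH (cat.), toluene, reflux, Dean–Stark
Reagents that add atoms: 2,2-dimethylpropane-1,3-diol, OCC(C)(C)CO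
Why: Acid-catalysed acetalisation with azeotropic removal of water; the 5,5-dimethyl-1,3-dioxane is chosen as a sturdy aryl acetal that should pass the buffered chlorite oxidation and that shields the formyl group from enolate and hydride.

Step 5
Reactants: 6 2-[4-benzyloxy-3-methoxy-5-(prop-2-enyl)phenyl]-5,5-dimethyl-1,3-dioxane
Product: 7 2-[2-benzyloxy-5-(5,5-dimethyl-1,3-dioxan-2-yl)-3-methoxyphenyl]acetaldehyde
Conditions: OsO4 (2 mol%), NaIO4, 2,6-lutidine, 1,4-dioxane/H2O, rt
Reagents that add atoms: sodium periodate (oxygen relayed by catalytic OsO4), [Na+].[O-]I(=O)(=O)=O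
Why: Lemieux–Johnson oxidative cleavage of the only alkene; 2,6-lutidine keeps the medium near neutral for the acetal, and the enolisable arylacetaldehyde is taken on crude.

Step 6
Reactants: 7 2-[2-benzyloxy-5-(5,5-dimethyl-1,3-dioxan-2-yl)-3-methoxyphenyl]acetaldehyde
Product: 8 2-[2-benzyloxy-5-(5,5-dimethyl-1,3-dioxan-2-yl)-3-methoxyphenyl]acetic acid
Conditions: NaClO2, NaH2PO4, 2-methyl-2-butene, t-BuOH/H2O, 0 °C to rt
Reagents that add atoms: sodium chlorite, [Na+].[O-]Cl=O
Why: Pinnick oxidation of the aliphatic aldehyde; the alkene scavenger removes hypochlorous acid before it can chlorinate the electron-rich ring, and the buffered, short exposure should leave the dioxane acetal intact.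

Step 7
Reactants: 8 2-[2-benzyloxy-5-(5,5-dimethyl-1,3-dioxan-2-yl)-3-methoxyphenyl]acetic acid; 9 (R)-4-benzyl-2-oxazolidinone
Product: 11 (R)-4-benzyl-3-{2-[2-benzyloxy-5-(5,5-dimethyl-1,3-dioxan-2-yl)-3-methoxyphenyl]acetyl}oxazolidin-2-one, via pivalic mixed anhydride 10 (not isolated)
Conditions: t-BuCOCl, Et3N, THF, −20 °C; then LiCl, 9, −20 °C to rt
Reagents that add atoms: none
Why: N-acylation of the oxazolidinone through a mixed anhydride; the lithium-coordinated oxazolidinone attacks the less hindered arylacetyl carbonyl of 10, and no strong base is needed.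

Step 8
Reactants: 12 (4-benzyloxy-3-methoxyphenyl)methanol
Product: 13 1-benzyloxy-4-(bromomethyl)-2-methoxybenzene
Conditions: PBr3, Et2O, 0 °C
Reagents that add atoms: phosphorus tribromide, BrP(Br)Br
Why: Conversion of a benzylic alcohol into the bromide through its phosphite ester; the electron-rich bromide is reactive and is used promptly.

Step 9
Reactants: 11 (R)-4-benzyl-3-{2-[2-benzyloxy-5-(5,5-dimethyl-1,3-dioxan-2-yl)-3-methoxyphenyl]acetyl}oxazolidin-2-one; 13 1-benzyloxy-4-(bromomethyl)-2-methoxybenzene
Product: 15 (R)-4-benzyl-3-{(R)-2-[2-benzyloxy-5-(5,5-dimethyl-1,3-dioxan-2-yl)-3-methoxyphenyl]-3-(4-benzyloxy-3-methoxyphenyl)propanoyl}oxazolidin-2-one, via sodium Z-enolate 14 (not isolated)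
Conditions: NaN(SiMe3)2, THF, −78 °C; then 13, −78 to −40 °C
Reagents that add atoms: none
Why: Evans asymmetric alkylation; the chelated Z-enolate 14 is attacked by 13 on the face away from the benzyl group of the auxiliary, which with the (R)-auxiliary and an aryl substituent on the enolate should give the (R) centre that becomes C3. The reactive benzylic bromide allows a temperature at which the acidic α-aryl proton of 15 is not removed.

Step 10
Reactants: 15 (R)-4-benzyl-3-{(R)-2-[2-benzyloxy-5-(5,5-dimethyl-1,3-dioxan-2-yl)-3-methoxyphenyl]-3-(4-benzyloxy-3-methoxyphenyl)propanoyl}oxazolidin-2-one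
Product: 16 (R)-2-[2-benzyloxy-5-(5,5-dimethyl-1,3-dioxan-2-yl)-3-methoxyphenyl]-3-(4-benzyloxy-3-methoxyphenyl)propan-1-ol
Conditions: LiBH4, MeOH (1 equiv), THF, 0 °C
Reagents that add atoms: none
Why: Reductive cleavage of the N-acyl oxazolidinone; hydride attacks the exocyclic carbonyl under non-basic conditions, so the α-aryl stereocentre is kept and auxiliary 9 is recovered.

Step 11
Reactants: 16 (R)-2-[2-benzyloxy-5-(5,5-dimethyl-1,3-dioxan-2-yl)-3-methoxyphenyl]-3-(4-benzyloxy-3-methoxyphenyl)propan-1-ol
Product: 17 (R)-2-[2-benzyloxy-5-(5,5-dimethyl-1,3-dioxan-2-yl)-3-methoxyphenyl]-3-(4-benzyloxy-3-methoxyphenyl)propyl 2,2-dimethylpropanoate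
Conditions: t-BuCOCl, pyridine, DMAP (cat.), CH2Cl2, 0 °C to rt
Reagents that add atoms: pivaloyl chloride, CC(C)(C)C(Cl)=O
Why: DMAP-catalysed acylation of the primary alcohol; the pivalate resists migration to the phenol that is freed next, is inert to DDQ and to the phosphonate anion, and is removed later by the hydride that reduces the acrylate.

Step 12
Reactants: 17 (R)-2-[2-benzyloxy-5-(5,5-dimethyl-1,3-dioxan-2-yl)-3-methoxyphenyl]-3-(4-benzyloxy-3-methoxyphenyl)propyl 2,2-dimethylpropanoate
Product: 19 (R)-2-(5-formyl-2-hydroxy-3-methoxyphenyl)-3-(4-hydroxy-3-methoxyphenyl)propyl 2,2-dimethylpropanoate, via bisphenol acetal 18 (not isolated)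
Conditions: H2 (1 atm), 10% Pd/C, EtOAc, rt; filter; then 1 M HCl, THF, rt
Reagents that add atoms: water, O
Why: Catalytic hydrogenolysis of the two aryl benzyl ethers in a neutral aprotic solvent, then acid hydrolysis of the acetal, which becomes very labile once its para oxygen is a free phenol; the pivalate and the stereocentre are untouched.

Step 13
Reactants: 19 (R)-2-(5-formyl-2-hydroxy-3-methoxyphenyl)-3-(4-hydroxy-3-methoxyphenyl)propyl 2,2-dimethylpropanoate
Product: 21 [(2S,3R)-5-formyl-2-(4-hydroxy-3-methoxyphenyl)-7-methoxy-2,3-dihydro-1-benzofuran-3-yl]methyl 2,2-dimethylpropanoate, via para-quinone methide 20 (not isolated)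
Conditions: DDQ (1.05 equiv), dry CH2Cl2, 0 °C to rt, dark
Reagents that add atoms: none
Why: DDQ should form a charge-transfer complex with the electron-rich ring B phenol of 19 and remove, in net terms, a hydride from the CH2 para to its hydroxyl, giving para-quinone methide 20 and the hydroquinone of DDQ. The ring A phenol then adds to the exocyclic carbon of 20 (oxa-1,6-conjugate addition), which forms O1–C2, closes the dihydrofuran ring in a 5-exo-trig mode and restores the aromaticity of ring B. The closest known reaction type is the quinone oxidation of 4-alkylphenols to para-quinone methides with capture by an internal hydroxyl group, as in the oxidative cyclisation of 1-(2-hydroxyaryl)-3-(4-hydroxyaryl)propanes to flavans. The new stereocentre C2 is controlled by the existing C3 centre: the phenol should reach the face of the planar quinone methide that places ring B anti to the CH2O arm, and a cis isomer can reopen to 20 under the acidic hydroquinone by-product and reclose, so the trans (2S,3R) isomer is expected on kinetic and thermodynamic grounds. The step needs ring selectivity, which the substrate secures: ring A carries a para formyl group that raises its oxidation potential and has no para benzylic hydrogen, so only ring B can become a quinone methide. It also has to stop after one oxidation, which the near-stoichiometric charge of DDQ, the low temperature and the electron-poor aryl ether oxygen now attached to C2 should ensure. C3 is not involved, and the pivalate, the aldehyde and the methyl ethers are inert to DDQ.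

Step 14
Reactants: 21 [(2S,3R)-5-formyl-2-(4-hydroxy-3-methoxyphenyl)-7-methoxy-2,3-dihydro-1-benzofuran-3-yl]methyl 2,2-dimethylpropanoate
Product: 22 [(2S,3R)-2-[4-(tert-butyldimethylsilyloxy)-3-methoxyphenyl]-5-formyl-7-methoxy-2,3-dihydro-1-benzofuran-3-yl]methyl 2,2-dimethylpropanoate
Conditions: TBSCl, imidazole, DMF, rt
Reagents that add atoms: tert-butyldimethylsilyl chloride, CC(C)(C)[Si](C)(C)Cl
Why: Silylation of the only free phenol; it prevents the strong base of the next step from forming a phenoxide that could reopen the ring at C2 through the quinone methide.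

Step 15
Reactants: 22 [(2S,3R)-2-[4-(tert-butyldimethylsilyloxy)-3-methoxyphenyl]-5-formyl-7-methoxy-2,3-dihydro-1-benzofuran-3-yl]methyl 2,2-dimethylpropanoate
Product: 23 methyl (Z)-3-[(2S,3R)-2-[4-(tert-butyldimethylsilyloxy)-3-methoxyphenyl]-3-[(2,2-dimethylpropanoyloxy)methyl]-7-methoxy-2,3-dihydro-1-benzofuran-5-yl]prop-2-enoate
Conditions: (CF3CH2O)2P(O)CH2CO2Me, KN(SiMe3)2, 18-crown-6, THF, −78 °C
Reagents that add atoms: methyl bis(2,2,2-trifluoroethoxy)phosphorylacetate, COC(=O)CP(=O)(OCC(F)(F)F)OCC(F)(F)F
Why: Still–Gennari olefination; with the electron-poor phosphonate and a dissociated potassium counter-ion the elimination from the first-formed adduct is fast and irreversible, which gives the Z-acrylate under kinetic control.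

Step 16
Reactants: 23 methyl (Z)-3-[(2S,3R)-2-[4-(tert-butyldimethylsilyloxy)-3-methoxyphenyl]-3-[(2,2-dimethylpropanoyloxy)methyl]-7-methoxy-2,3-dihydro-1-benzofuran-5-yl]prop-2-enoate
Product: 24 (Z)-3-[(2S,3R)-2-[4-(tert-butyldimethylsilyloxy)-3-methoxyphenyl]-3-(hydroxymethyl)-7-methoxy-2,3-dihydro-1-benzofuran-5-yl]prop-2-en-1-ol
Conditions: i-Bu2AlH (excess), CH2Cl2, −78 to −20 °C
Reagents that add atoms: none
Why: Hydride reduction with i-Bu2AlH; the conjugated methyl ester is reduced 1,2 to the allylic alcohol with retention of the Z geometry, the pivalate is cleaved in the same operation, and the aryl silyl ether and the benzylic ether are inert.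

Step 17
Reactants: 24 (Z)-3-[(2S,3R)-2-[4-(tert-butyldimethylsilyloxy)-3-methoxyphenyl]-3-(hydroxymethyl)-7-methoxy-2,3-dihydro-1-benzofuran-5-yl]prop-2-en-1-ol
Product: 25 (Z)-3-[(2S,3R)-2-[4-(tert-butyldimethylsilyloxy)-3-methoxyphenyl]-3-(hydroxymethyl)-7-methoxy-2,3-dihydro-1-benzofuran-5-yl]prop-2-enal
Conditions: MnO2 (activated, excess), CH2Cl2, rt, dark
Reagents that add atoms: none
Why: Chemoselective allylic oxidation; activated MnO2 oxidises the cinnamyl-type alcohol far faster than the saturated primary alcohol on C3, and the neutral heterogeneous conditions with short contact in the dark should keep the Z geometry.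

Step 18
Reactants: 26 4-hydroxybenzoic acid
Product: 28 4-(tert-butyldimethylsilyloxy)benzoic acid, via bis-silyl derivative 27 (not isolated)
Conditions: TBSCl (2.2 equiv), imidazole, DMF, rt; then AcOH/THF/H2O, rt
Reagents that add atoms: tert-butyldimethylsilyl chloride, CC(C)(C)[Si](C)(C)Cl
Why: Exhaustive silylation then selective hydrolysis; the silyl ester of 27 is cleaved by dilute aqueous acid while the aryl silyl ether is stable to it.

Step 19
Reactants: 25 (Z)-3-[(2S,3R)-2-[4-(tert-butyldimethylsilyloxy)-3-methoxyphenyl]-3-(hydroxymethyl)-7-methoxy-2,3-dihydro-1-benzofuran-5-yl]prop-2-enal; 28 4-(tert-butyldimethylsilyloxy)benzoic acid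
Product: 30 [(2S,3R)-2-[4-(tert-butyldimethylsilyloxy)-3-methoxyphenyl]-7-methoxy-5-[(Z)-3-oxoprop-1-enyl]-2,3-dihydro-1-benzofuran-3-yl]methyl 4-(tert-butyldimethylsilyloxy)benzoate, via acid chloride 29 (not isolated)
Conditions: 28, (COCl)2, DMF (cat.), CH2Cl2, 0 °C to rt; concentrate; then 25, pyridine, CH2Cl2, 0 °C, dark
Reagents that add atoms: none
Why: Acid chloride formation under DMF catalysis and O-acylation of the primary alcohol with pyridine as base; no strongly nucleophilic catalyst is used, so conjugate addition–elimination at the Z-enal should not occur.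

Step 20
Reactants: 30 [(2S,3R)-2-[4-(tert-butyldimethylsilyloxy)-3-methoxyphenyl]-7-methoxy-5-[(Z)-3-oxoprop-1-enyl]-2,3-dihydro-1-benzofuran-3-yl]methyl 4-(tert-butyldimethylsilyloxy)benzoate
Product: 31 [(2S,3R)-2-(4-hydroxy-3-methoxyphenyl)-7-methoxy-5-[(Z)-3-oxoprop-1-enyl]-2,3-dihydro-1-benzofuran-3-yl]methyl 4-hydroxybenzoate
Conditions: Bu4NF, AcOH (1:1), THF, 0 °C
Reagents that add atoms: none
Why: Fluoride-mediated cleavage of both aryl silyl ethers; the acetic acid buffer keeps the released phenols protonated, so phenoxide-driven ring opening at C2, isomerisation of the Z-enal and ester cleavage should be avoided.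

## Compound list

1 | vanillin (4-hydroxy-3-methoxybenzaldehyde) | COc1cc(C=O)ccc1O | starting material
2 | allyl bromide | C=CCBr | starting material
3 | 3-methoxy-4-(prop-2-enyloxy)benzaldehyde | COc1cc(C=O)ccc1OCC=C | intermediate
4 | 4-hydroxy-3-methoxy-5-(prop-2-enyl)benzaldehyde | COc1cc(C=O)cc(CC=C)c1O | intermediate
5 | 4-benzyloxy-3-methoxy-5-(prop-2-enyl)benzaldehyde | COc1cc(C=O)cc(CC=C)c1OCc1ccccc1 | intermediate
6 | 2-[4-benzyloxy-3-methoxy-5-(prop-2-enyl)phenyl]-5,5-dimethyl-1,3-dioxane | COc1cc(C2OCC(C)(C)CO2)cc(CC=C)c1OCc1ccccc1 | intermediate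
7 | 2-[2-benzyloxy-5-(5,5-dimethyl-1,3-dioxan-2-yl)-3-methoxyphenyl]acetaldehyde | COc1cc(C2OCC(C)(C)CO2)cc(CC=O)c1OCc1ccccc1 | intermediate
8 | 2-[2-benzyloxy-5-(5,5-dimethyl-1,3-dioxan-2-yl)-3-methoxyphenyl]acetic acid | COc1cc(C2OCC(C)(C)CO2)cc(CC(=O)O)c1OCc1ccccc1 | intermediate
9 | (R)-4-benzyl-2-oxazolidinone | O=C1N[C@H](Cc2ccccc2)CO1 | starting material
10 | 2-[2-benzyloxy-5-(5,5-dimethyl-1,3-dioxan-2-yl)-3-methoxyphenyl]acetic 2,2-dimethylpropanoic anhydride (not isolated) | COc1cc(C2OCC(C)(C)CO2)cc(CC(=O)OC(=O)C(C)(C)C)c1OCc1ccccc1 | intermediate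
11 | (R)-4-benzyl-3-{2-[2-benzyloxy-5-(5,5-dimethyl-1,3-dioxan-2-yl)-3-methoxyphenyl]acetyl}oxazolidin-2-one | COc1cc(C2OCC(C)(C)CO2)cc(CC(=O)N2C(=O)OC[C@H]2Cc2ccccc2)c1OCc1ccccc1 | intermediate
12 | (4-benzyloxy-3-methoxyphenyl)methanol | COc1cc(CO)ccc1OCc1ccccc1 | starting material
13 | 1-benzyloxy-4-(bromomethyl)-2-methoxybenzene | COc1cc(CBr)ccc1OCc1ccccc1 | intermediate
14 | sodium (Z)-enolate of 11 (not isolated) | [Na+].[O-]/C(=C\c1cc(C2OCC(C)(C)CO2)cc(OC)c1OCc1ccccc1)N1C(=O)OC[C@H]1Cc1ccccc1 | intermediate
15 | (R)-4-benzyl-3-{(R)-2-[2-benzyloxy-5-(5,5-dimethyl-1,3-dioxan-2-yl)-3-methoxyphenyl]-3-(4-benzyloxy-3-methoxyphenyl)propanoyl}oxazolidin-2-one | COc1cc(C2OCC(C)(C)CO2)cc([C@@H](Cc2ccc(OCc3ccccc3)c(OC)c2)C(=O)N2C(=O)OC[C@H]2Cc2ccccc2)c1OCc1ccccc1 | intermediate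
16 | (R)-2-[2-benzyloxy-5-(5,5-dimethyl-1,3-dioxan-2-yl)-3-methoxyphenyl]-3-(4-benzyloxy-3-methoxyphenyl)propan-1-ol | COc1cc(C2OCC(C)(C)CO2)cc([C@@H](Cc2ccc(OCc3ccccc3)c(OC)c2)CO)c1OCc1ccccc1 | intermediate
17 | (R)-2-[2-benzyloxy-5-(5,5-dimethyl-1,3-dioxan-2-yl)-3-methoxyphenyl]-3-(4-benzyloxy-3-methoxyphenyl)propyl 2,2-dimethylpropanoate | COc1cc(C2OCC(C)(C)CO2)cc([C@@H](Cc2ccc(OCc3ccccc3)c(OC)c2)COC(=O)C(C)(C)C)c1OCc1ccccc1 | intermediate
18 | (R)-2-[5-(5,5-dimethyl-1,3-dioxan-2-yl)-2-hydroxy-3-methoxyphenyl]-3-(4-hydroxy-3-methoxyphenyl)propyl 2,2-dimethylpropanoate (not isolated) | COc1cc(C2OCC(C)(C)CO2)cc([C@@H](Cc2ccc(O)c(OC)c2)COC(=O)C(C)(C)C)c1O | intermediate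
19 | (R)-2-(5-formyl-2-hydroxy-3-methoxyphenyl)-3-(4-hydroxy-3-methoxyphenyl)propyl 2,2-dimethylpropanoate | COc1cc(C=O)cc([C@@H](Cc2ccc(O)c(OC)c2)COC(=O)C(C)(C)C)c1O | intermediate
20 | (R)-2-(5-formyl-2-hydroxy-3-methoxyphenyl)-3-(3-methoxy-4-oxocyclohexa-2,5-dien-1-ylidene)propyl 2,2-dimethylpropanoate (not isolated) | COc1cc(C=O)cc([C@@H](C=C2C=CC(=O)C(OC)=C2)COC(=O)C(C)(C)C)c1O | intermediate
21 | [(2S,3R)-5-formyl-2-(4-hydroxy-3-methoxyphenyl)-7-methoxy-2,3-dihydro-1-benzofuran-3-yl]methyl 2,2-dimethylpropanoate | COc1cc([C@H]2Oc3c(OC)cc(C=O)cc3[C@@H]2COC(=O)C(C)(C)C)ccc1O | intermediate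
22 | [(2S,3R)-2-[4-(tert-butyldimethylsilyloxy)-3-methoxyphenyl]-5-formyl-7-methoxy-2,3-dihydro-1-benzofuran-3-yl]methyl 2,2-dimethylpropanoate | COc1cc([C@H]2Oc3c(OC)cc(C=O)cc3[C@@H]2COC(=O)C(C)(C)C)ccc1O[Si](C)(C)C(C)(C)C | intermediate
23 | methyl (Z)-3-[(2S,3R)-2-[4-(tert-butyldimethylsilyloxy)-3-methoxyphenyl]-3-[(2,2-dimethylpropanoyloxy)methyl]-7-methoxy-2,3-dihydro-1-benzofuran-5-yl]prop-2-enoate | COc1cc([C@H]2Oc3c(OC)cc(/C=C\C(=O)OC)cc3[C@@H]2COC(=O)C(C)(C)C)ccc1O[Si](C)(C)C(C)(C)C | intermediate
24 | (Z)-3-[(2S,3R)-2-[4-(tert-butyldimethylsilyloxy)-3-methoxyphenyl]-3-(hydroxymethyl)-7-methoxy-2,3-dihydro-1-benzofuran-5-yl]prop-2-en-1-ol | COc1cc([C@H]2Oc3c(OC)cc(/C=C\CO)cc3[C@@H]2CO)ccc1O[Si](C)(C)C(C)(C)C | intermediate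
25 | (Z)-3-[(2S,3R)-2-[4-(tert-butyldimethylsilyloxy)-3-methoxyphenyl]-3-(hydroxymethyl)-7-methoxy-2,3-dihydro-1-benzofuran-5-yl]prop-2-enal | COc1cc([C@H]2Oc3c(OC)cc(/C=C\C=O)cc3[C@@H]2CO)ccc1O[Si](C)(C)C(C)(C)C | intermediate
26 | 4-hydroxybenzoic acid | OC(=O)c1ccc(O)cc1 | starting material
27 | tert-butyldimethylsilyl 4-(tert-butyldimethylsilyloxy)benzoate (not isolated) | CC(C)(C)[Si](C)(C)OC(=O)c1ccc(O[Si](C)(C)C(C)(C)C)cc1 | intermediate
28 | 4-(tert-butyldimethylsilyloxy)benzoic acid | CC(C)(C)[Si](C)(C)Oc1ccc(C(=O)O)cc1 | intermediate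
29 | 4-(tert-butyldimethylsilyloxy)benzoyl chloride (not isolated) | CC(C)(C)[Si](C)(C)Oc1ccc(C(Cl)=O)cc1 | intermediate
30 | [(2S,3R)-2-[4-(tert-butyldimethylsilyloxy)-3-methoxyphenyl]-7-methoxy-5-[(Z)-3-oxoprop-1-enyl]-2,3-dihydro-1-benzofuran-3-yl]methyl 4-(tert-butyldimethylsilyloxy)benzoate | COc1cc([C@H]2Oc3c(OC)cc(/C=C\C=O)cc3[C@@H]2COC(=O)c2ccc(O[Si](C)(C)C(C)(C)C)cc2)ccc1O[Si](C)(C)C(C)(C)C | intermediate
31 | [(2S,3R)-2-(4-hydroxy-3-methoxyphenyl)-7-methoxy-5-[(Z)-3-oxoprop-1-enyl]-2,3-dihydro-1-benzofuran-3-yl]methyl 4-hydroxybenzoate | COc1cc([C@H]2Oc3c(OC)cc(/C=C\C=O)cc3[C@@H]2COC(=O)c2ccc(O)cc2)ccc1O | target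

## Step count and least certain steps

Total: 20 steps. Longest linear sequence: 18 steps (steps 1 to 7, 9 to 17, 19 and 20, from vanillin 1). Steps 8 and 18 are one-step side branches.

**Key step, step 13.** The most likely failure is oxidation running past the desired stage. Product 21 still carries a free ring B phenol, and its C2–H is benzylic and next to oxygen, so a second hydride loss and aromatisation to the 2-arylbenzofuran could compete. Quinone methide 20 could also tautomerise to a hydroxystilbene before the phenol captures it. The fallback generates the same electrophile without an oxidant, from a benzylic alcohol. It sets out from acid 8 and returns at 21.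
- Acid 8 is coupled, as in step 7, with (S)-4-benzyl-2-oxazolidinone to give (S)-4-benzyl-3-{2-[2-benzyloxy-5-(5,5-dimethyl-1,3-dioxan-2-yl)-3-methoxyphenyl]acetyl}oxazolidin-2-one F1.
- A Bu2BOTf/i-Pr2NEt syn-aldol reaction with 4-benzyloxy-3-methoxybenzaldehyde gives (S)-4-benzyl-3-{(2S,3S)-2-[2-benzyloxy-5-(5,5-dimethyl-1,3-dioxan-2-yl)-3-methoxyphenyl]-3-(4-benzyloxy-3-methoxyphenyl)-3-hydroxypropanoyl}oxazolidin-2-one F2. The antipodal auxiliary is needed because the boron aldol and the sodium enolate alkylation address opposite enolate faces. The carbinol configuration does not matter, since that centre is ionised later.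
- LiBH4 gives (1S,2R)-2-[2-benzyloxy-5-(5,5-dimethyl-1,3-dioxan-2-yl)-3-methoxyphenyl]-1-(4-benzyloxy-3-methoxyphenyl)propane-1,3-diol F3.
- Pivaloyl chloride in pyridine acylates the primary hydroxyl selectively to give (2R,3S)-2-[2-benzyloxy-5-(5,5-dimethyl-1,3-dioxan-2-yl)-3-methoxyphenyl]-3-(4-benzyloxy-3-methoxyphenyl)-3-hydroxypropyl 2,2-dimethylpropanoate F4.
- Hydrogenolysis over Pd/C in ethyl acetate and dilute acid give (2R,3S)-2-(5-formyl-2-hydroxy-3-methoxyphenyl)-3-hydroxy-3-(4-hydroxy-3-methoxyphenyl)propyl 2,2-dimethylpropanoate F5.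
- Catalytic camphorsulfonic acid in CH2Cl2 ionises the para-hydroxybenzylic alcohol, and the ring A phenol closes the same O1–C2 bond trans to the C3 arm, giving 21.

**Step 12.** The concern is reduction at the masked formyl carbon: hydrogenolysis of the benzylic acetal C–O bonds on palladium, or of the aldehyde once it is unmasked, alongside the debenzylation. The fallback removes the benzyl groups without hydrogen. It sets out from 17 and returns at 19.
- Compound 17 is hydrolysed with 2 M HCl in THF to (R)-2-(2-benzyloxy-5-formyl-3-methoxyphenyl)-3-(4-benzyloxy-3-methoxyphenyl)propyl 2,2-dimethylpropanoate F6.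
- BCl3 with pentamethylbenzene as cation scavenger in CH2Cl2 at −78 °C cleaves both aryl benzyl ethers and leaves the pivalate, the aldehyde and the methyl ethers, giving 19.

**Step 17.** The concern is Z to E isomerisation of the enal on the oxide surface during a slow oxidation, or incomplete conversion. The fallback avoids oxidising an alcohol at all. It sets out from 22 and returns at 25.
- Aldehyde 22 is olefinated under the conditions of step 15 with the bis(2,2,2-trifluoroethyl) phosphonoacetamide of N,O-dimethylhydroxylamine. This gives (Z)-3-[(2S,3R)-2-[4-(tert-butyldimethylsilyloxy)-3-methoxyphenyl]-3-[(2,2-dimethylpropanoyloxy)methyl]-7-methoxy-2,3-dihydro-1-benzofuran-5-yl]-N-methoxy-N-methylprop-2-enamide F7.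
- i-Bu2AlH at −78 °C converts the amide into the aldehyde through its stable chelated adduct and cleaves the pivalate in the same operation, giving 25.

**Step 20.** The concern is that fluoride or a transient phenoxide isomerises the Z-enal. A phenoxide could also open the ring at C2, because the ring A oxygen is a good leaving group once it is para to the enal. The fallback makes the enal after the deprotection. It sets out from 30 and returns at 31.
- Luche reduction (NaBH4, CeCl3·7H2O, MeOH, −40 °C) reduces the enal 1,2 and leaves the ester. It gives [(2S,3R)-2-[4-(tert-butyldimethylsilyloxy)-3-methoxyphenyl]-5-[(Z)-3-hydroxyprop-1-enyl]-7-methoxy-2,3-dihydro-1-benzofuran-3-yl]methyl 4-(tert-butyldimethylsilyloxy)benzoate F8.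
- Buffered Bu4NF gives [(2S,3R)-2-(4-hydroxy-3-methoxyphenyl)-5-[(Z)-3-hydroxyprop-1-enyl]-7-methoxy-2,3-dihydro-1-benzofuran-3-yl]methyl 4-hydroxybenzoate F9. In this compound ring A no longer carries an acceptor and is a poor leaving group.
- MnO2 in CH2Cl2 then oxidises the Z-cinnamyl alcohol in the presence of the free phenols, as in the oxidation of coniferyl alcohol to coniferaldehyde, and gives 31.

## Further compounds

F1 | step 13 | (S)-4-benzyl-3-{2-[2-benzyloxy-5-(5,5-dimethyl-1,3-dioxan-2-yl)-3-methoxyphenyl]acetyl}oxazolidin-2-one | COc1cc(C2OCC(C)(C)CO2)cc(CC(=O)N2C(=O)OC[C@@H]2Cc2ccccc2)c1OCc1ccccc1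
F2 | step 13 | (S)-4-benzyl-3-{(2S,3S)-2-[2-benzyloxy-5-(5,5-dimethyl-1,3-dioxan-2-yl)-3-methoxyphenyl]-3-(4-benzyloxy-3-methoxyphenyl)-3-hydroxypropanoyl}oxazolidin-2-one | COc1cc(C2OCC(C)(C)CO2)cc([C@@H]([C@H](O)c2ccc(OCc3ccccc3)c(OC)c2)C(=O)N2C(=O)OC[C@@H]2Cc2ccccc2)c1OCc1ccccc1
F3 | step 13 | (1S,2R)-2-[2-benzyloxy-5-(5,5-dimethyl-1,3-dioxan-2-yl)-3-methoxyphenyl]-1-(4-benzyloxy-3-methoxyphenyl)propane-1,3-diol | COc1cc(C2OCC(C)(C)CO2)cc([C@@H]([C@H](O)c2ccc(OCc3ccccc3)c(OC)c2)CO)c1OCc1ccccc1
F4 | step 13 | (2R,3S)-2-[2-benzyloxy-5-(5,5-dimethyl-1,3-dioxan-2-yl)-3-methoxyphenyl]-3-(4-benzyloxy-3-methoxyphenyl)-3-hydroxypropyl 2,2-dimethylpropanoate | COc1cc(C2OCC(C)(C)CO2)cc([C@@H]([C@H](O)c2ccc(OCc3ccccc3)c(OC)c2)COC(=O)C(C)(C)C)c1OCc1ccccc1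
F5 | step 13 | (2R,3S)-2-(5-formyl-2-hydroxy-3-methoxyphenyl)-3-hydroxy-3-(4-hydroxy-3-methoxyphenyl)propyl 2,2-dimethylpropanoate | COc1cc(C=O)cc([C@@H]([C@H](O)c2ccc(O)c(OC)c2)COC(=O)C(C)(C)C)c1O
F6 | step 12 | (R)-2-(2-benzyloxy-5-formyl-3-methoxyphenyl)-3-(4-benzyloxy-3-methoxyphenyl)propyl 2,2-dimethylpropanoate | COc1cc(C=O)cc([C@@H](Cc2ccc(OCc3ccccc3)c(OC)c2)COC(=O)C(C)(C)C)c1OCc1ccccc1
F7 | step 17 | (Z)-3-[(2S,3R)-2-[4-(tert-butyldimethylsilyloxy)-3-methoxyphenyl]-3-[(2,2-dimethylpropanoyloxy)methyl]-7-methoxy-2,3-dihydro-1-benzofuran-5-yl]-N-methoxy-N-methylprop-2-enamide | COc1cc([C@H]2Oc3c(OC)cc(/C=C\C(=O)N(C)OC)cc3[C@@H]2COC(=O)C(C)(C)C)ccc1O[Si](C)(C)C(C)(C)C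
F8 | step 20 | [(2S,3R)-2-[4-(tert-butyldimethylsilyloxy)-3-methoxyphenyl]-5-[(Z)-3-hydroxyprop-1-enyl]-7-methoxy-2,3-dihydro-1-benzofuran-3-yl]methyl 4-(tert-butyldimethylsilyloxy)benzoate | COc1cc([C@H]2Oc3c(OC)cc(/C=C\CO)cc3[C@@H]2COC(=O)c2ccc(O[Si](C)(C)C(C)(C)C)cc2)ccc1O[Si](C)(C)C(C)(C)C
F9 | step 20 | [(2S,3R)-2-(4-hydroxy-3-methoxyphenyl)-5-[(Z)-3-hydroxyprop-1-enyl]-7-methoxy-2,3-dihydro-1-benzofuran-3-yl]methyl 4-hydroxybenzoate | COc1cc([C@H]2Oc3c(OC)cc(/C=C\CO)cc3[C@@H]2COC(=O)c2ccc(O)cc2)ccc1O
A1 | alternative 1 | methyl (2S,3R)-7-bromo-2-[4-(tert-butyldimethylsilyloxy)-3-methoxyphenyl]-3-[(tert-butyldimethylsilyloxy)methyl]-2,3-dihydro-1-benzofuran-5-carboxylate | COc1cc([C@H]2Oc3c(Br)cc(C(=O)OC)cc3[C@@H]2CO[Si](C)(C)C(C)(C)C)ccc1O[Si](C)(C)C(C)(C)C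
A2 | alternative 1 | (4R,5S)-5-[4-(tert-butyldimethylsilyloxy)-3-methoxyphenyl]-4-[(tert-butyldimethylsilyloxy)methyl]oxolan-2-one | COc1cc([C@H]2OC(=O)C[C@@H]2CO[Si](C)(C)C(C)(C)C)ccc1O[Si](C)(C)C(C)(C)C
A3 | alternative 1 | tert-butyl-[[(4R,5S)-5-[4-(tert-butyldimethylsilyloxy)-3-methoxyphenyl]-4-[(tert-butyldimethylsilyloxy)methyl]-4,5-dihydrofuran-2-yl]oxy]dimethylsilane | COc1cc([C@H]2OC(O[Si](C)(C)C(C)(C)C)=C[C@@H]2CO[Si](C)(C)C(C)(C)C)ccc1O[Si](C)(C)C(C)(C)C
A4 | alternative 1 | methyl 3-bromo-2-oxo-2H-pyran-5-carboxylate | COC(=O)C1=COC(=O)C(Br)=C1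
A5 | alternative 2 | methyl (2S,3S)-2-(4-acetoxy-3-methoxyphenyl)-5-bromo-7-methoxy-2,3-dihydro-1-benzofuran-3-carboxylate | COc1cc([C@H]2Oc3c(OC)cc(Br)cc3[C@@H]2C(=O)OC)ccc1OC(C)=O
A6 | alternative 2 | (2S)-2-(4-acetoxy-3-methoxyphenyl)-6-bromo-8-methoxy-2,3-dihydro-4H-chromen-4-one | COc1cc([C@H]2Oc3c(OC)cc(Br)cc3C(=O)C2)ccc1OC(C)=O
A7 | alternative 3 | [(2S,3R)-5-bromo-7-methoxy-2-[3-methoxy-4-(triisopropylsilyloxy)phenyl]-2,3-dihydro-1-benzofuran-3-yl]methanol | COc1cc([C@H]2Oc3c(OC)cc(Br)cc3[C@@H]2CO)ccc1O[Si](C(C)C)(C(C)C)C(C)C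
A8 | alternative 3 | 4-bromo-2-methoxy-6-[(E)-2-[3-methoxy-4-(triisopropylsilyloxy)phenyl]ethenyl]phenol | COc1cc(/C=C/c2cc(Br)cc(OC)c2O)ccc1O[Si](C(C)C)(C(C)C)C(C)C
A9 | alternative 3 | formaldehyde | C=O
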